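Ring F (O1', C2', C3', C4', C4a', C8a') is not closed directly. It is traced back to a trans-2,3-disubstituted 2,3-dihydrobenzofuran in which O1' is still bonded to C3' and benzylic C2' carries a mesylate. In one operation O1' displaces the mesylate, acetate opens the resulting bicyclic oxiranium ion at C3', and the five-membered ring becomes ring F with the O1'–C2' bond and the C2'/C3' stereocentres in place. The feature exploited is that in ring F O1' sits on benzylic C2', with the C2' aryl cis to the C3' oxygen and trans to the C4' oxygen. The precursor carries the complete all-cis upper flavan (rings A–C) on C6'.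

Key step: step 15

Labels: unprimed atoms and rings A (benzo), B (2-aryl) and C (pyran) belong to the upper flavan; primed atoms and rings D (central benzo ring), E (2'-aryl) and F (pyran) belong to the lower unit. The open-chain and dihydrobenzofuran intermediates keep the primed labels of the atoms they become. Ar = 3,4-bis(benzyloxy)phenyl. Fl = all-cis (2R,3R,4S)-7,8-bis(benzyloxy)-2-Ar-3-(pivaloyloxy)chroman-4-yl. Fl(OH) = the same group with a free 3-hydroxyl.

Assumption: the (R)-configured catalyst of step 9 is taken to give the sense drawn; if that sense proves opposite, the antipodal catalyst is used and nothing else changes.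

Step 1
Reactants: 1 2,3,4-trihydroxybenzaldehyde
Product: 2 3,4-bis(benzyloxy)-2-hydroxybenzaldehyde
Conditions: BnBr (2.1 equiv), K2CO3 (2.2 equiv), DMF, 0 °C → rt
Reagents that add atoms: benzyl bromide, BrCc1ccccc1
Why: Williamson etherification in which the 4-OH (para to the formyl group) and then the 3-OH react, whereas the 2-OH is held in a hydrogen bond to the carbonyl group and should stay free when only two equivalents of halide are offered.

Step 2
Reactants: 2 3,4-bis(benzyloxy)-2-hydroxybenzaldehyde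
Product: 3 3,4-bis(benzyloxy)-5-bromo-2-hydroxybenzaldehyde
Conditions: NBS, MeCN, 0 °C → rt
Reagents that add atoms: N-bromosuccinimide, O=C1CCC(=O)N1Br
Why: Electrophilic aromatic bromination goes to C5, which is para to the free phenol and ortho to the 4-benzyloxy group, while C6 lies ortho to the deactivating formyl group.

Step 3
Reactants: 3 3,4-bis(benzyloxy)-5-bromo-2-hydroxybenzaldehyde
Product: 4 3,4-bis(benzyloxy)-5-bromo-2-(triisopropylsilyloxy)benzaldehyde
Conditions: TIPSCl, imidazole, DMF, rt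
Reagents that add atoms: chlorotriisopropylsilane, CC(C)[Si](Cl)(C(C)C)C(C)C
Why: Phenol silylation; the triisopropylsilyl ether should survive the aryllithium, the Brønsted acid and the Et2Zn/Ti(OiPr)4 steps and later leaves with fluoride when the phenoxide is needed.

Step 4
Reactants: 4 3,4-bis(benzyloxy)-5-bromo-2-(triisopropylsilyloxy)benzaldehyde
Product: 5 2-[3,4-bis(benzyloxy)-5-bromo-2-(triisopropylsilyloxy)phenyl]-1,3-dioxolane
Conditions: (TMSOCH2)2, TMSOTf (5 mol%), CH2Cl2, −78 → −20 °C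
Reagents that add atoms: 1,2-bis(trimethylsilyloxy)ethane, C[Si](C)(C)OCCO[Si](C)(C)C
Why: Noyori acetalisation under aprotic conditions masks the formyl group for the halogen–lithium exchange without touching the aryl silyl ether.

Step 5
Reactants: 5 2-[3,4-bis(benzyloxy)-5-bromo-2-(triisopropylsilyloxy)phenyl]-1,3-dioxolane, 2 3,4-bis(benzyloxy)-2-hydroxybenzaldehyde
Product: 8 [3,4-bis(benzyloxy)-2-hydroxyphenyl][2,3-bis(benzyloxy)-5-(1,3-dioxolan-2-yl)-4-(triisopropylsilyloxy)phenyl]methanol (racemic carbinol), via aryllithium 6 (not isolated), via sodium phenoxide 7 (not isolated)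
Conditions: 5, n-BuLi, THF, −78 °C; 2, NaH, THF, 0 °C; combine, −78 → −20 °C; H2O
Reagents that add atoms: none
Why: Bromine–lithium exchange at −78 °C is faster than attack on the dioxolane or the ethers, and 1,2-addition of the aryllithium to the formyl group of the phenoxide gives the o-hydroxybenzhydrol directly; the carbinol configuration is irrelevant because this carbon becomes planar in step 8.

Step 6
Reactants: 9 3,4-bis(benzyloxy)benzaldehyde
Product: 10 1,2-bis(benzyloxy)-4-ethynylbenzene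
Conditions: dimethyl (1-diazo-2-oxopropyl)phosphonate, K2CO3, MeOH, rt
Reagents that add atoms: dimethyl (1-diazo-2-oxopropyl)phosphonate, COP(=O)(OC)C(=[N+]=[N-])C(C)=O
Why: Seyferth–Gilbert homologation with the Ohira–Bestmann reagent converts the aldehyde into the terminal alkyne under mild base that benzyl ethers tolerate.

Step 7
Reactants: 10 1,2-bis(benzyloxy)-4-ethynylbenzene
Product: 11 (Z)-2-[3,4-bis(benzyloxy)phenyl]ethenyl 2,2-dimethylpropanoate
Conditions: pivalic acid, Ru(methallyl)2(dppb) (2 mol%), toluene, 50 °C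
Reagents that add atoms: pivalic acid, CC(C)(C)C(=O)O
Why: Ruthenium-catalysed anti-Markovnikov addition of a carboxylic acid to a terminal alkyne runs through a vinylidene complex and gives the Z-enol ester, which places the future C3 oxygen cis to ring B.

Step 8
Reactants: 8 [3,4-bis(benzyloxy)-2-hydroxyphenyl][2,3-bis(benzyloxy)-5-(1,3-dioxolan-2-yl)-4-(triisopropylsilyloxy)phenyl]methanol, 11 (Z)-2-[3,4-bis(benzyloxy)phenyl]ethenyl 2,2-dimethylpropanoate
Product: 14 3,4-bis(benzyloxy)-5-Fl-2-(triisopropylsilyloxy)benzaldehyde, via o-quinone methide 12 (not isolated), via dioxolane cycloadduct 13 (not isolated)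
Conditions: 3,3'-bis(2,4,6-triisopropylphenyl)-BINOL N-triflylphosphoramide (10 mol%, enantiomer chosen for 2R,3R,4S), 4 Å MS, CH2Cl2, −30 °C → rt; then 1 M HCl, THF, rt
Reagents that add atoms: water, O
Why: Acid-catalysed dehydration gives the E-configured o-quinone methide as an ion pair with the chiral phosphoramide anion, and an inverse-electron-demand hetero-Diels–Alder reaction follows in which the enol ester reacts as an electron-rich styrene (pivaloyloxy-bearing carbon to C4, aryl-bearing carbon to O1), ring B sits endo and the Z geometry is carried over, so C2, C3 and C4 are set all-cis in one event with the absolute sense fixed by the methide face that the chiral anion leaves open; dilute acid then unmasks the formyl group.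

Step 9
Reactants: 14 3,4-bis(benzyloxy)-5-Fl-2-(triisopropylsilyloxy)benzaldehyde, 10 1,2-bis(benzyloxy)-4-ethynylbenzene
Product: 16 (1R)-3-Ar-1-[3,4-bis(benzyloxy)-5-Fl-2-(triisopropylsilyloxy)phenyl]prop-2-yn-1-ol, via alkynylzinc 15 (not isolated)
Conditions: 10 (3 equiv), Et2Zn (3 equiv), toluene, reflux; (R)-BINOL (40 mol%), Ti(OiPr)4 (1 equiv), CH2Cl2, rt; then 14, rt
Reagents that add atoms: none
Why: Catalytic asymmetric addition of an alkynylzinc to an aryl aldehyde under Ti(OiPr)4/BINOL control delivers the alkynyl group to the Re face of the formyl group and so sets C4' (R in this compound), the remote upper stereocentres exerting no meaningful bias.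

Step 10
Reactants: 16 (1R)-3-Ar-1-[3,4-bis(benzyloxy)-5-Fl-2-(triisopropylsilyloxy)phenyl]prop-2-yn-1-ol
Product: 17 (1R,2Z)-3-Ar-1-[3,4-bis(benzyloxy)-5-Fl-2-(triisopropylsilyloxy)phenyl]prop-2-en-1-ol
Conditions: H2 (1 atm), Pd/CaCO3 poisoned with Pb(OAc)2 (Lindlar catalyst), quinoline, EtOAc, rt
Reagents that add atoms: none
Why: Lindlar semihydrogenation adds hydrogen syn on the poisoned surface and stops at the Z-alkene, and aryl benzyl ethers are not cleaved by this catalyst.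

Step 11
Reactants: 17 (1R,2Z)-3-Ar-1-[3,4-bis(benzyloxy)-5-Fl-2-(triisopropylsilyloxy)phenyl]prop-2-en-1-ol
Product: 18 (S)-[(2R,3S)-3-Ar-oxiran-2-yl][3,4-bis(benzyloxy)-5-Fl-2-(triisopropylsilyloxy)phenyl]methanol
Conditions: mCPBA, NaHCO3, CH2Cl2, 0 °C
Reagents that add atoms: 3-chloroperoxybenzoic acid, OOC(=O)c1cccc(Cl)c1
Why: Hydroxyl-directed peracid epoxidation of a Z-allylic alcohol, in which allylic 1,3-strain puts the C4'–H bond in the alkene plane and the hydrogen-bonded peracid attacks syn to the hydroxyl group, should give the threo cis-epoxide (C3' R, C2' S), the bicarbonate buffer protecting the acid-labile aryl epoxide.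

Step 12
Reactants: 18 (S)-[(2R,3S)-3-Ar-oxiran-2-yl][3,4-bis(benzyloxy)-5-Fl-2-(triisopropylsilyloxy)phenyl]methanol
Product: 19 tert-butyldimethylsilyl ether of 18 at the C4' oxygen
Conditions: TBSCl, imidazole, DMAP (cat.), DMF, rt
Reagents that add atoms: tert-butylchlorodimethylsilane, CC(C)(C)[Si](C)(C)Cl
Why: Silylation of the only free hydroxyl under non-acidic conditions leaves the aryl epoxide intact and blocks the C4' oxygen before the C2' hydroxyl has to be sulfonylated.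

Step 13
Reactants: 19 tert-butyldimethylsilyl ether of 18 at the C4' oxygen
Product: 21 (S)-Ar[(2R,3S)-6,7-bis(benzyloxy)-3-(tert-butyldimethylsilyloxy)-5-Fl-2,3-dihydro-1-benzofuran-2-yl]methanol, via phenoxide 20 (not isolated)
Conditions: TBAF (1.1 equiv), THF, 0 °C → rt; H2O
Reagents that add atoms: none
Why: Fluoride cleaves the aryl silyl ether much faster than the hindered secondary alkyl silyl ether, and the released phenoxide opens the cis-epoxide at the proximal carbon C3' with inversion in a 5-exo-tet closure, which gives the trans-2,3-disubstituted dihydrobenzofuran and leaves the C2' oxygen as a free benzylic alcohol of unchanged configuration.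

Step 14
Reactants: 21 (S)-Ar[(2R,3S)-6,7-bis(benzyloxy)-3-(tert-butyldimethylsilyloxy)-5-Fl-2,3-dihydro-1-benzofuran-2-yl]methanol
Product: 22 methanesulfonate of 21 at the C2' oxygen
Conditions: Ms2O, Et3N, CH2Cl2, −20 °C; cold aq. NaHCO3; no chromatography, used at once
Reagents that add atoms: methanesulfonic anhydride, CS(=O)(=O)OS(C)(=O)=O
Why: O-sulfonylation of the single free hydroxyl breaks only the O–H bond and so retains C2', and the anhydride is chosen so that no chloride is present to displace the labile benzylic sulfonate.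

Step 15
Reactants: 22 methanesulfonate of 21 at the C2' oxygen
Product: 24 (2R,3S,4S)-7,8-bis(benzyloxy)-2-Ar-4-(tert-butyldimethylsilyloxy)-6-Fl-chroman-3-yl acetate, via oxiranium ion 23 (not isolated)
Conditions: Zn(OAc)2 (5 equiv), AcOH–THF–H2O, 0 → 40 °C
Reagents that add atoms: acetic acid, CC(=O)O; zinc diacetate, CC(=O)[O-].CC(=O)[O-].[Zn+2]
Why: As the mesylate leaves with zinc assistance, ring oxygen O1' attacks C2' from the rear (3-exo-tet, inversion at C2') and gives a bicyclic oxiranium ion in which O1' bridges C2' and C3'. Acetate then opens the three-membered ring at C3' anti to O1' (second inversion), so the O1'–C3' bond is exchanged for O1'–C2' and the five-membered ring becomes ring F; ring F is thus closed by the 3-exo-tet step followed by cleavage of the bond shared by the two small rings, not by a direct 6-endo attack. The closest known reaction type is the Zn(OAc)2-promoted ring expansion of 2-(1-sulfonyloxyalkyl)tetrahydrofurans and 2,3-dihydrobenzofurans to 3-acyloxytetrahydropyrans and chroman-3-yl esters. C2' is controlled by the configuration of the sulfonate-bearing carbon (anti participation, S to R) and C3' by the configuration of the ring carbon (anti opening), so the trans-dihydrobenzofuran maps onto the 2',3'-cis-3',4'-trans chroman. The step needs acetate to end on C3' and participation to be faster than free ionisation: capture at benzylic C2' only gives an ester that re-ionises to the same oxiranium ion whereas the C3' acetate is inert, and the mild chloride-free medium and the electron-withdrawing oxygen next to C2' disfavour unassisted ionisation.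

Step 16
Reactants: 24 (2R,3S,4S)-7,8-bis(benzyloxy)-2-Ar-4-(tert-butyldimethylsilyloxy)-6-Fl-chroman-3-yl acetate
Product: 25 (2R,3S,4S)-7,8-bis(benzyloxy)-2-Ar-4-(tert-butyldimethylsilyloxy)-6-Fl(OH)-chroman-3-ol
Conditions: i-Bu2AlH (DIBAL-H, excess), CH2Cl2, −78 → 0 °C; aq. KNa tartrate
Reagents that add atoms: none
Why: Hydride reduction cleaves the acetate and the hindered pivalate without base and leaves the benzyl ethers, the silyl ether and all stereocentres untouched.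

Step 17
Reactants: 25 (2R,3S,4S)-7,8-bis(benzyloxy)-2-Ar-4-(tert-butyldimethylsilyloxy)-6-Fl(OH)-chroman-3-ol
Product: 26 (2R,3R,4S)-7,8-bis(benzyloxy)-2-Ar-6-Fl(OH)-chromane-3,4-diol
Conditions: TBAF, AcOH (1:1), THF, rt
Reagents that add atoms: none
Why: Buffered fluoride removes the last silyl group under near-neutral conditions, which avoids acid-induced ionisation of the benzylic C4'–O bond.

Step 18
Reactants: 26 (2R,3R,4S)-7,8-bis(benzyloxy)-2-Ar-6-Fl(OH)-chromane-3,4-diol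
Product: 27 CNP0143773.1
Conditions: H2 (1 atm), Pd(OH)2/C, THF–MeOH–H2O, rt; handled under argon
Reagents that add atoms: none
Why: Hydrogenolysis of the eight aryl benzyl ethers over Pd(OH)2/C under neutral conditions is much faster than cleavage of the cyclic benzylic ether bonds or of the free benzylic C4' hydroxyl.

Compound list
1 | 2,3,4-trihydroxybenzaldehyde | O=Cc1ccc(O)c(O)c1O | starting material
2 | 3,4-bis(benzyloxy)-2-hydroxybenzaldehyde | O=Cc1ccc(OCc9ccccc9)c(OCc9ccccc9)c1O | intermediate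
3 | 3,4-bis(benzyloxy)-5-bromo-2-hydroxybenzaldehyde | O=Cc1cc(Br)c(OCc9ccccc9)c(OCc9ccccc9)c1O | intermediate
4 | 3,4-bis(benzyloxy)-5-bromo-2-(triisopropylsilyloxy)benzaldehyde | O=Cc1cc(Br)c(OCc9ccccc9)c(OCc9ccccc9)c1O[Si](C(C)C)(C(C)C)C(C)C | intermediate
5 | 2-[3,4-bis(benzyloxy)-5-bromo-2-(triisopropylsilyloxy)phenyl]-1,3-dioxolane | O1CCOC1c2cc(Br)c(OCc9ccccc9)c(OCc9ccccc9)c2O[Si](C(C)C)(C(C)C)C(C)C | intermediate
6 | [2,3-bis(benzyloxy)-5-(1,3-dioxolan-2-yl)-4-(triisopropylsilyloxy)phenyl]lithium | O1CCOC1c2cc([Li])c(OCc9ccccc9)c(OCc9ccccc9)c2O[Si](C(C)C)(C(C)C)C(C)C | intermediate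
7 | sodium 2,3-bis(benzyloxy)-6-formylphenoxide | [Na+].[O-]c1c(C=O)ccc(OCc9ccccc9)c1OCc9ccccc9 | intermediate
8 | [3,4-bis(benzyloxy)-2-hydroxyphenyl][2,3-bis(benzyloxy)-5-(1,3-dioxolan-2-yl)-4-(triisopropylsilyloxy)phenyl]methanol, racemic at the carbinol carbon | OC(c1ccc(OCc9ccccc9)c(OCc9ccccc9)c1O)c1cc(C2OCCO2)c(O[Si](C(C)C)(C(C)C)C(C)C)c(OCc9ccccc9)c1OCc9ccccc9 | intermediate
9 | 3,4-bis(benzyloxy)benzaldehyde | O=Cc1ccc(OCc2ccccc2)c(OCc2ccccc2)c1 | starting material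
10 | 1,2-bis(benzyloxy)-4-ethynylbenzene | C#Cc1ccc(OCc9ccccc9)c(OCc9ccccc9)c1 | intermediate
11 | (Z)-2-[3,4-bis(benzyloxy)phenyl]ethenyl 2,2-dimethylpropanoate | CC(C)(C)C(=O)O/C=C\c1ccc(OCc9ccccc9)c(OCc9ccccc9)c1 | intermediate
12 | (E)-o-quinone methide, 2,3-bis(benzyloxy)-6-{[2,3-bis(benzyloxy)-5-(1,3-dioxolan-2-yl)-4-(triisopropylsilyloxy)phenyl]methylidene}cyclohexa-2,4-dien-1-one | O=C1C(OCc9ccccc9)=C(OCc9ccccc9)C=C\C1=C/c1cc(C2OCCO2)c(O[Si](C(C)C)(C(C)C)C(C)C)c(OCc9ccccc9)c1OCc9ccccc9 | intermediate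
13 | 2-[3,4-bis(benzyloxy)-5-Fl-2-(triisopropylsilyloxy)phenyl]-1,3-dioxolane, upper flavan all-cis (2R,3R,4S) | O(Cc9ccccc9)c1ccc([C@H]2Oc3c(ccc(OCc9ccccc9)c3OCc9ccccc9)[C@@H](c3cc(C5OCCO5)c(O[Si](C(C)C)(C(C)C)C(C)C)c(OCc9ccccc9)c3OCc9ccccc9)[C@H]2OC(=O)C(C)(C)C)cc1OCc9ccccc9 | intermediate
14 | 3,4-bis(benzyloxy)-5-Fl-2-(triisopropylsilyloxy)benzaldehyde | O(Cc9ccccc9)c1ccc([C@H]2Oc3c(ccc(OCc9ccccc9)c3OCc9ccccc9)[C@@H](c3cc(C=O)c(O[Si](C(C)C)(C(C)C)C(C)C)c(OCc9ccccc9)c3OCc9ccccc9)[C@H]2OC(=O)C(C)(C)C)cc1OCc9ccccc9 | intermediate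
15 | ethyl{[3,4-bis(benzyloxy)phenyl]ethynyl}zinc | CC[Zn]C#Cc1ccc(OCc9ccccc9)c(OCc9ccccc9)c1 | intermediate
16 | (1R)-3-Ar-1-[3,4-bis(benzyloxy)-5-Fl-2-(triisopropylsilyloxy)phenyl]prop-2-yn-1-ol | O(Cc9ccccc9)c1ccc([C@H]2Oc3c(ccc(OCc9ccccc9)c3OCc9ccccc9)[C@@H](c3cc([C@H](O)C#Cc5ccc(OCc9ccccc9)c(OCc9ccccc9)c5)c(O[Si](C(C)C)(C(C)C)C(C)C)c(OCc9ccccc9)c3OCc9ccccc9)[C@H]2OC(=O)C(C)(C)C)cc1OCc9ccccc9 | intermediate
17 | (1R,2Z)-3-Ar-1-[3,4-bis(benzyloxy)-5-Fl-2-(triisopropylsilyloxy)phenyl]prop-2-en-1-ol | O(Cc9ccccc9)c1ccc([C@H]2Oc3c(ccc(OCc9ccccc9)c3OCc9ccccc9)[C@@H](c3cc([C@H](O)/C=C\c5ccc(OCc9ccccc9)c(OCc9ccccc9)c5)c(O[Si](C(C)C)(C(C)C)C(C)C)c(OCc9ccccc9)c3OCc9ccccc9)[C@H]2OC(=O)C(C)(C)C)cc1OCc9ccccc9 | intermediate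
18 | (S)-[(2R,3S)-3-Ar-oxiran-2-yl][3,4-bis(benzyloxy)-5-Fl-2-(triisopropylsilyloxy)phenyl]methanol, threo, cis-epoxide | O(Cc9ccccc9)c1ccc([C@H]2Oc3c(ccc(OCc9ccccc9)c3OCc9ccccc9)[C@@H](c3cc([C@H](O)[C@H]6O[C@H]6c5ccc(OCc9ccccc9)c(OCc9ccccc9)c5)c(O[Si](C(C)C)(C(C)C)C(C)C)c(OCc9ccccc9)c3OCc9ccccc9)[C@H]2OC(=O)C(C)(C)C)cc1OCc9ccccc9 | intermediate
19 | tert-butyldimethylsilyl ether of 18 at the C4' oxygen | O(Cc9ccccc9)c1ccc([C@H]2Oc3c(ccc(OCc9ccccc9)c3OCc9ccccc9)[C@@H](c3cc([C@H](O[Si](C)(C)C(C)(C)C)[C@H]6O[C@H]6c5ccc(OCc9ccccc9)c(OCc9ccccc9)c5)c(O[Si](C(C)C)(C(C)C)C(C)C)c(OCc9ccccc9)c3OCc9ccccc9)[C@H]2OC(=O)C(C)(C)C)cc1OCc9ccccc9 | intermediate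
20 | tetrabutylammonium phenoxide of 19 (aryl silyl group removed, C8a' oxygen anionic) | CCCC[N+](CCCC)(CCCC)CCCC.O(Cc9ccccc9)c1ccc([C@H]2Oc3c(ccc(OCc9ccccc9)c3OCc9ccccc9)[C@@H](c3cc([C@H](O[Si](C)(C)C(C)(C)C)[C@H]6O[C@H]6c5ccc(OCc9ccccc9)c(OCc9ccccc9)c5)c([O-])c(OCc9ccccc9)c3OCc9ccccc9)[C@H]2OC(=O)C(C)(C)C)cc1OCc9ccccc9 | intermediate
21 | (S)-Ar[(2R,3S)-6,7-bis(benzyloxy)-3-(tert-butyldimethylsilyloxy)-5-Fl-2,3-dihydro-1-benzofuran-2-yl]methanol, 2,3-trans | O(Cc9ccccc9)c1ccc([C@H]2Oc3c(ccc(OCc9ccccc9)c3OCc9ccccc9)[C@@H](c3cc4c(c(OCc9ccccc9)c3OCc9ccccc9)O[C@H]([C@@H](O)c3ccc(OCc9ccccc9)c(OCc9ccccc9)c3)[C@H]4O[Si](C)(C)C(C)(C)C)[C@H]2OC(=O)C(C)(C)C)cc1OCc9ccccc9 | intermediate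
22 | (S)-Ar[(2S,3S)-6,7-bis(benzyloxy)-3-(tert-butyldimethylsilyloxy)-5-Fl-2,3-dihydro-1-benzofuran-2-yl]methyl methanesulfonate, same spatial arrangement as 21, 2,3-trans | O(Cc9ccccc9)c1ccc([C@H]2Oc3c(ccc(OCc9ccccc9)c3OCc9ccccc9)[C@@H](c3cc4c(c(OCc9ccccc9)c3OCc9ccccc9)O[C@H]([C@@H](OS(C)(=O)=O)c3ccc(OCc9ccccc9)c(OCc9ccccc9)c3)[C@H]4O[Si](C)(C)C(C)(C)C)[C@H]2OC(=O)C(C)(C)C)cc1OCc9ccccc9 | intermediate
23 | bicyclic oxiranium ion, O1' bonded to C8a', C3' and C2' (C2' inverted relative to 22) | O(Cc9ccccc9)c1ccc([C@H]2Oc3c(ccc(OCc9ccccc9)c3OCc9ccccc9)[C@@H](c3cc4c(c(OCc9ccccc9)c3OCc9ccccc9)[O+]5[C@H]([C@H]5c3ccc(OCc9ccccc9)c(OCc9ccccc9)c3)[C@H]4O[Si](C)(C)C(C)(C)C)[C@H]2OC(=O)C(C)(C)C)cc1OCc9ccccc9 | intermediate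
24 | (2R,3S,4S)-7,8-bis(benzyloxy)-2-Ar-4-(tert-butyldimethylsilyloxy)-6-Fl-chroman-3-yl acetate, 2,3-cis, 3,4-trans | O(Cc9ccccc9)c1ccc([C@H]2Oc3c(ccc(OCc9ccccc9)c3OCc9ccccc9)[C@@H](c3cc4c(c(OCc9ccccc9)c3OCc9ccccc9)O[C@H](c3ccc(OCc9ccccc9)c(OCc9ccccc9)c3)[C@H](OC(C)=O)[C@H]4O[Si](C)(C)C(C)(C)C)[C@H]2OC(=O)C(C)(C)C)cc1OCc9ccccc9 | intermediate
25 | (2R,3S,4S)-7,8-bis(benzyloxy)-2-Ar-4-(tert-butyldimethylsilyloxy)-6-Fl(OH)-chroman-3-ol | O(Cc9ccccc9)c1ccc([C@H]2Oc3c(ccc(OCc9ccccc9)c3OCc9ccccc9)[C@@H](c3cc4c(c(OCc9ccccc9)c3OCc9ccccc9)O[C@H](c3ccc(OCc9ccccc9)c(OCc9ccccc9)c3)[C@H](O)[C@H]4O[Si](C)(C)C(C)(C)C)[C@H]2O)cc1OCc9ccccc9 | intermediate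
26 | (2R,3R,4S)-7,8-bis(benzyloxy)-2-Ar-6-Fl(OH)-chromane-3,4-diol (octa-O-benzyl ether of the target) | O(Cc9ccccc9)c1ccc([C@H]2Oc3c(ccc(OCc9ccccc9)c3OCc9ccccc9)[C@@H](c3cc4c(c(OCc9ccccc9)c3OCc9ccccc9)O[C@H](c3ccc(OCc9ccccc9)c(OCc9ccccc9)c3)[C@H](O)[C@H]4O)[C@H]2O)cc1OCc9ccccc9 | intermediate
27 | CNP0143773.1, (2R,3R,4S)-2-(3,4-dihydroxyphenyl)-6-[(2R,3R,4R)-2-(3,4-dihydroxyphenyl)-3,7,8-trihydroxychroman-4-yl]chromane-3,4,7,8-tetrol | Oc1ccc([C@H]2Oc3c(ccc(O)c3O)[C@@H](c3cc4c(c(O)c3O)O[C@H](c3ccc(O)c(O)c3)[C@H](O)[C@H]4O)[C@H]2O)cc1O | target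

Total step count: 18. Longest linear sequence: 16 steps (steps 1–5 and 8–18, from 1).

Steps most likely to fail

Step 8. The chiral anion may not discriminate the two faces of the o-quinone methide well enough, and the Z information may be eroded if C–C and C–O bond formation separate. The fallback replaces catalyst control by a covalent auxiliary and diastereomer separation. It sets out from alkyne 10: Ru(methallyl)2(dppb)-catalysed addition of N-Boc-L-proline gives the Z-enol prolinate F1. Cycloaddition of F1 with benzhydrol 8 under diphenyl phosphate proceeds through 12 and gives two all-cis diastereomers, the (2R,3R,4S) prolinate F2 and the (2S,3S,4R) prolinate F3, which are separated by chromatography or crystallisation. Methanolysis of F2 (K2CO3, MeOH) gives the flavan-3-ol F4, and pivaloylation (PivCl, DMAP, pyridine) rejoins the route at 13, which is hydrolysed to 14 as in step 8.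

Step 15. Ionisation of the benzylic sulfonate may outrun participation by O1', which would cost the configuration at C2', or elimination may intervene. The fallback closes ring F directly and sets out from 19. Buffered fluoride (TBAF/AcOH, THF, 0 °C) frees the epoxy phenol F5 without base-induced closure. Catalytic camphorsulfonic acid in CH2Cl2 at −40 °C then promotes anti attack of the phenol on the aryl-activated epoxide carbon C2' (6-endo, inversion). This gives the chroman-3'-ol F6, which has the configuration of 24. i-Bu2AlH removes the pivalate and the route is rejoined at 25.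

Step 9. Delivery of the alkynyl group to the hindered ortho-silyloxy aldehyde may show weak facial control. The fallback sets C4' by reagent-controlled ketone reduction and sets out from 14. The lithium acetylide F7 (from 10 and n-BuLi, THF, −78 °C) adds to give the C4'-epimeric propargylic alcohols F8. MnO2 oxidises them to the ynone F9. Reduction with BH3·SMe2 and (S)-2-methyl-CBS-oxazaborolidine, the alkynyl group acting as the small substituent, gives 16, where the route is rejoined.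

Further compounds
F1 | step 8 | (Z)-2-[3,4-bis(benzyloxy)phenyl]ethenyl (2S)-1-(tert-butoxycarbonyl)pyrrolidine-2-carboxylate | CC(C)(C)OC(=O)N1CCC[C@H]1C(=O)O/C=C\c1ccc(OCc9ccccc9)c(OCc9ccccc9)c1
F2 | step 8 | analogue of 13 with the N-Boc-L-prolyl ester in place of the pivalate, upper flavan (2R,3R,4S) | O(Cc9ccccc9)c1ccc([C@H]2Oc3c(ccc(OCc9ccccc9)c3OCc9ccccc9)[C@@H](c3cc(C5OCCO5)c(O[Si](C(C)C)(C(C)C)C(C)C)c(OCc9ccccc9)c3OCc9ccccc9)[C@H]2OC(=O)[C@@H]6CCCN6C(=O)OC(C)(C)C)cc1OCc9ccccc9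
F3 | step 8 | diastereomer of F2 with the upper flavan (2S,3S,4R) | O(Cc9ccccc9)c1ccc([C@@H]2Oc3c(ccc(OCc9ccccc9)c3OCc9ccccc9)[C@H](c3cc(C5OCCO5)c(O[Si](C(C)C)(C(C)C)C(C)C)c(OCc9ccccc9)c3OCc9ccccc9)[C@@H]2OC(=O)[C@@H]6CCCN6C(=O)OC(C)(C)C)cc1OCc9ccccc9
F4 | step 8 | analogue of 13 with a free 3-hydroxyl, 2-[3,4-bis(benzyloxy)-5-Fl(OH)-2-(triisopropylsilyloxy)phenyl]-1,3-dioxolane | O(Cc9ccccc9)c1ccc([C@H]2Oc3c(ccc(OCc9ccccc9)c3OCc9ccccc9)[C@@H](c3cc(C5OCCO5)c(O[Si](C(C)C)(C(C)C)C(C)C)c(OCc9ccccc9)c3OCc9ccccc9)[C@H]2O)cc1OCc9ccccc9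
F5 | step 15 | free phenol of 19 (neutral form of 20) | O(Cc9ccccc9)c1ccc([C@H]2Oc3c(ccc(OCc9ccccc9)c3OCc9ccccc9)[C@@H](c3cc([C@H](O[Si](C)(C)C(C)(C)C)[C@H]6O[C@H]6c5ccc(OCc9ccccc9)c(OCc9ccccc9)c5)c(O)c(OCc9ccccc9)c3OCc9ccccc9)[C@H]2OC(=O)C(C)(C)C)cc1OCc9ccccc9
F6 | step 15 | (2R,3S,4S)-7,8-bis(benzyloxy)-2-Ar-4-(tert-butyldimethylsilyloxy)-6-Fl-chroman-3-ol | O(Cc9ccccc9)c1ccc([C@H]2Oc3c(ccc(OCc9ccccc9)c3OCc9ccccc9)[C@@H](c3cc4c(c(OCc9ccccc9)c3OCc9ccccc9)O[C@H](c3ccc(OCc9ccccc9)c(OCc9ccccc9)c3)[C@H](O)[C@H]4O[Si](C)(C)C(C)(C)C)[C@H]2OC(=O)C(C)(C)C)cc1OCc9ccccc9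
F7 | step 9 | {[3,4-bis(benzyloxy)phenyl]ethynyl}lithium | [Li]C#Cc1ccc(OCc9ccccc9)c(OCc9ccccc9)c1
F8 | step 9 | 16 as a mixture with its C4' epimer (C4' undefined) | O(Cc9ccccc9)c1ccc([C@H]2Oc3c(ccc(OCc9ccccc9)c3OCc9ccccc9)[C@@H](c3cc(C(O)C#Cc5ccc(OCc9ccccc9)c(OCc9ccccc9)c5)c(O[Si](C(C)C)(C(C)C)C(C)C)c(OCc9ccccc9)c3OCc9ccccc9)[C@H]2OC(=O)C(C)(C)C)cc1OCc9ccccc9
F9 | step 9 | 3-Ar-1-[3,4-bis(benzyloxy)-5-Fl-2-(triisopropylsilyloxy)phenyl]prop-2-yn-1-one | O(Cc9ccccc9)c1ccc([C@H]2Oc3c(ccc(OCc9ccccc9)c3OCc9ccccc9)[C@@H](c3cc(C(=O)C#Cc5ccc(OCc9ccccc9)c(OCc9ccccc9)c5)c(O[Si](C(C)C)(C(C)C)C(C)C)c(OCc9ccccc9)c3OCc9ccccc9)[C@H]2OC(=O)C(C)(C)C)cc1OCc9ccccc9
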